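**The ratio.** I started from a ratio of turnover frequencies, meaning product made per hour on the straight stretch of a run, divided by the catalyst loading. Amber read 6.35 h⁻¹ and red read 21.7 h⁻¹, so the turnover ratio, hot run over cold run, read 3.41. That is 0.533 of a power of ten across the span from 12 °C to 40 °C, and I laid the logarithm of turnover on a straight line over temperature.

all flasks: substrate 0.20 M (fed, over 6.0 h)
- amber: coupling partner 1.2 equiv; free catalyst 0.32 mol%; temperature 12 °C; run made earlier; the fed solution adds 0.25 times the starting volume
- red: coupling partner 1.2 equiv; free catalyst 0.51 mol%; temperature 40 °C; run made earlier; the fed solution adds 0.25 times the starting volume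
- larch: coupling partner 1.20 equiv; free catalyst 0.23 mol%; temperature 25 °C; the fed solution adds 0.25 times the starting volume; time 6.0 h
- maple: coupling partner 1.20 equiv; free catalyst 0.23 mol%; temperature 0 °C; the fed solution adds 0.25 times the starting volume; time 6.0 h
- ash: coupling partner 1.20 equiv; free catalyst 0.23 mol%; temperature 50 °C; the fed solution adds 0.25 times the starting volume; time 6.0 h

- amber (time / h: product / %): 0.833: 0; 2.50: 0.3; 4.00: 5.8; 6.00: 10.3; 10.0: 18.0; 12.0: 19.8
- red (time / h: product / %): 0.200: 0.7; 0.667: 5.0; 1.00: 8.3; 1.33: 9.4; 2.50: 24.2; 3.00: 30.8

(standard deviation of a reading: 1 percentage point)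

* the flask that comes out highest in amount of product, in percent of the substrate charged, or "all alike" when all lie within 1.5 percentage points (larch / maple / ash / all alike)
* product at the end, in percent of the substrate charged, larch
* product at the end, in percent of the substrate charged, maple
* product at the end, in percent of the substrate charged, ash

- charges are per starting volume, the dose included; the dosed solution carries all of it
- what was read earlier has a scatter of 1 percentage point, one standard deviation
- steps that have been proposed: substrate + free catalyst <-> catalyst intermediate A; catalyst intermediate A -> catalyst intermediate B; coupling partner + catalyst intermediate B <-> catalyst intermediate C; catalyst intermediate C <-> free catalyst + product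
- percentages count the whole charge, also what has not yet gone in

**Temperature.** Temperature is the setting that differs among the new flasks, so I moved along that line by hand and got 3.75 h⁻¹ for maple, 11.2 h⁻¹ for larch and 33.6 h⁻¹ for ash. Ash therefore stood higher than either of the others. Over 6.0 h at the given loading, my reckoning gave 5.18% for maple, 15.5% for larch and 46.4% for ash. Amber had read only 0.3% at 2.50 h, so I suspected a lag and took my maple figure as high.

**Catalyst loading.** By hand, the rate follows the loading, and at 0.23 mol% ash's throughput came to 0.0773 h⁻¹ of the charge. The new flasks share that loading, so in my reckoning it scaled them alike and left their order as it was.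

**The dose.** The feed delivered 0.167 h⁻¹ of the charge, twice ash's throughput, so I expected substrate to pile up in ash and the catalyst, not the dosing time, to set the pace.

**The forecast.** The forecast named ash, with 13.5% for larch (9% to 19%), 3.2% for maple (1% to 6.5%) and 38% for ash (24% to 52%), and it warned that “weaker substrate binding could flatten the rate there”. For ash it stood lower than my figure.

**The result.** Ash came out highest at 53.8%, with larch at 22.8% and maple at 1.58%.

    substrate + free catalyst ⇌ catalyst intermediate A (K = 6.60 M⁻¹, k = 420 M⁻¹ min⁻¹, Ea = 42.0 kJ mol⁻¹, ΔH = −7.00 kJ mol⁻¹)
    catalyst intermediate A → catalyst intermediate B (k = 1.50 min⁻¹, Ea = 86.0 kJ mol⁻¹)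
    coupling partner + catalyst intermediate B ⇌ catalyst intermediate C (K = 13.0 M⁻¹, k = 7.00 M⁻¹ min⁻¹, Ea = 66.0 kJ mol⁻¹, ΔH = −28.0 kJ mol⁻¹)
    catalyst intermediate C ⇌ free catalyst + product (K = 0.0900 M, k = 140 min⁻¹, Ea = 73.0 kJ mol⁻¹, ΔH = −45.0 kJ mol⁻¹)
    (constants at 25 °C)

At the end of ash, catalyst intermediate B, the resting state, held 60.8% of the catalyst, more than any other form, while 46.0% of the substrate stood unbound. Carried up to 50 °C, the ratio 3.41 gave ash a throughput that puts a conversion of substrate of 0.7 at 9.05 h, and ash reached that conversion at 8.90 h.

(The numbers in the tables are simulated for an exercise.)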